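**Plan**

1. Retrosynthesis: after removal of the silyl and benzyl groups, four bonds of chromanone ring B are cut together (C8–C8a, C5–C6, C7–C8, C4a–C5). This gives a dihydropyranonyl α-diazo ketone carrying ring A on the diazo carbon, plus 1-(triisopropylsilyloxy)propyne.
2. Enabling feature: ring B (C4a, C5 OH, C6 CH3, C7 OH, C8 CH2 bridge, C8a) has O1 of ring C (O1, C2, C3, C4) on C8a beside the bridge. O1 is already bonded to the carbon that migrates, so only the 8-substituted chromanone can form.
3. Further cuts: the diazo group (diazo transfer to an enaminone), then the C–C(=O) bond between the ring A side chain and the pyranone (acylation of an aldehyde enamine by the acid chloride from butopyronoxyl).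
4. Ring A comes from 2-methylphloroglucinol: Friedel–Crafts acylation, O-allylation para to the acyl group and Claisen shift to C5′, O-methylation at C4′, benzylation, hydroboration–oxidation to the propanal.
5. Forward order: ring A is elaborated, ring C is bought, the three-carbon chain joins them, ring B closes last, then fluoride and hydrogenolysis free the phenols.
6. Stereochemistry: the single (R) centre is bought as (R)-2-methylbutanoic acid; no other permanent stereocentre is formed and later steps avoid enolising that ketone.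

Key step: step 12

Assumption: commercial butopyronoxyl is used as the cyclic 2,3-dihydropyran-4-one ester (any open-chain tautomer recloses in the acidic work-up of step 8), and (R)-2-methylbutanoic acid is bought in high enantiomeric purity.

Locants and abbreviation: the carbons of ring A carry primed numbers, C1′ (acyl), C2′ (OH), C3′ (CH3), C4′ (OCH3), C5′ (bridge), C6′ (OH); the chromanone is O1, C2, C3, C4, C4a, C5–C8, C8a. Ar = 2,4-bis(benzyloxy)-6-methoxy-5-methyl-3-[(2R)-2-methylbutanoyl]phenyl, which is protected ring A attached through C5′.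

**Route**

Step 1
Reactants: 1 2-methylphloroglucinol; 2 (R)-2-methylbutanoic acid
Product: 4 (R)-2-methyl-1-(2,4,6-trihydroxy-3-methylphenyl)butan-1-one, via acid chloride 3 (not isolated)
Conditions: (COCl)2, cat. DMF, CH2Cl2, 0 °C → rt; then 1, AlCl3, PhNO2, 0 °C → rt
Reagents that add atoms: none
Why: Friedel–Crafts acylation at one of the two equivalent free ring positions of 1 should stop at the mono-ketone because the product is deactivated, and the α-stereocentre of 2 is carried through a base-free sequence at or below room temperature (enantiomeric purity to be checked at this stage).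

Step 2
Reactants: 4 (R)-2-methyl-1-(2,4,6-trihydroxy-3-methylphenyl)butan-1-one
Product: 5 (R)-1-[2,6-dihydroxy-3-methyl-4-(prop-2-en-1-yloxy)phenyl]-2-methylbutan-1-one
Conditions: allyl alcohol, PPh3, DIAD, THF, 0 °C → rt
Reagents that add atoms: allyl alcohol, C=CCO
Why: Mitsunobu etherification should pick the C4′ hydroxyl, which is para to the acyl group, the most acidic and the only one not hydrogen-bonded to the ketone, and it cannot give C-allylation.

Step 3
Reactants: 5 (R)-1-[2,6-dihydroxy-3-methyl-4-(prop-2-en-1-yloxy)phenyl]-2-methylbutan-1-one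
Product: 6 (R)-2-methyl-1-[2,4,6-trihydroxy-3-methyl-5-(prop-2-en-1-yl)phenyl]butan-1-one
Conditions: 1,2-dichlorobenzene (degassed), 170 °C
Reagents that add atoms: none
Why: the aromatic Claisen rearrangement ([3,3] shift) can only end at C5′, the sole ortho position bearing hydrogen (migration to the methylated C3′ can only revert), and the neutral medium should leave the ketone α-centre alone.

Step 4
Reactants: 6 (R)-2-methyl-1-[2,4,6-trihydroxy-3-methyl-5-(prop-2-en-1-yl)phenyl]butan-1-one
Product: 7 (R)-1-[2,6-dihydroxy-4-methoxy-3-methyl-5-(prop-2-en-1-yl)phenyl]-2-methylbutan-1-one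
Conditions: MeI (1.05 equiv), K2CO3, acetone, 0 °C → rt
Reagents that add atoms: iodomethane, CI
Why: Williamson etherification with one equivalent of MeI should again take only the acidic, non-chelated C4′ hydroxyl, the two ortho hydroxyls being held by hydrogen bonds to the ketone.

Step 5
Reactants: 7 (R)-1-[2,6-dihydroxy-4-methoxy-3-methyl-5-(prop-2-en-1-yl)phenyl]-2-methylbutan-1-one
Product: 8 (R)-1-[2,6-bis(benzyloxy)-4-methoxy-3-methyl-5-(prop-2-en-1-yl)phenyl]-2-methylbutan-1-one
Conditions: BnBr, K2CO3, cat. Bu4NI, DMF, 40 °C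
Reagents that add atoms: benzyl bromide, BrCc1ccccc1
Why: exhaustive Williamson O-benzylation is clean because the ring has no free carbon left for C-alkylation and K2CO3 is too weak to enolise the hindered aryl ketone.

Step 6
Reactants: 8 (R)-1-[2,6-bis(benzyloxy)-4-methoxy-3-methyl-5-(prop-2-en-1-yl)phenyl]-2-methylbutan-1-one
Product: 10 3-Ar-propan-1-ol, via alkylborane 9 (not isolated)
Conditions: 9-BBN, THF, 0 °C → rt; then 30% H2O2, aq NaOAc, 0 °C → rt
Reagents that add atoms: hydrogen peroxide, OO
Why: anti-Markovnikov hydroboration–oxidation with 9-BBN places boron on the terminal carbon and ignores the di-ortho-substituted aryl ketone, and acetate-buffered peroxide oxidises the C–B bond without enolising that ketone.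

Step 7
Reactants: 10 3-Ar-propan-1-ol
Product: 11 3-Ar-propanal
Conditions: Dess–Martin periodinane, CH2Cl2, 0 °C → rt
Reagents that add atoms: none
Why: Dess–Martin oxidation takes a primary alcohol to the aldehyde under neutral conditions without over-oxidation or epimerisation.

Step 8
Reactants: 12 butopyronoxyl (butyl 2,2-dimethyl-4-oxo-3,4-dihydro-2H-pyran-6-carboxylate)
Product: 13 2,2-dimethyl-4-oxo-3,4-dihydro-2H-pyran-6-carboxylic acid
Conditions: LiOH (1.2 equiv), THF/H2O, 0 °C; then 1 M HCl to pH 2
Reagents that add atoms: lithium hydroxide (LiOH), [Li+].[OH-]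
Why: ester saponification at 0 °C should be faster than attack on the vinylogous ester, and any ring-opened material recloses to the dihydropyranone on acidification, as it does when this ring system is made.

Step 9
Reactants: 11 3-Ar-propanal; 13 2,2-dimethyl-4-oxo-3,4-dihydro-2H-pyran-6-carboxylic acid
Product: 16 (E)-2-(Ar-methyl)-1-(2,2-dimethyl-4-oxo-3,4-dihydro-2H-pyran-6-yl)-3-(pyrrolidin-1-yl)prop-2-en-1-one, via pyranone acid chloride 14 (not isolated), via pyrrolidine enamine 15 (not isolated)
Conditions: 13: (COCl)2, cat. DMF, CH2Cl2, 0 °C → rt, evaporate; 11: pyrrolidine (1.05 equiv), 4 Å MS, CH2Cl2, 0 °C; then 14, Et3N, −20 °C → rt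
Reagents that add atoms: pyrrolidine, C1CCNC1
Why: in this Stork enamine acylation the enamine of the unhindered aldehyde is acylated at its β-carbon by an acid chloride that has no α-hydrogen (so no ketene pathway), and loss of HCl to Et3N gives the stable push–pull enaminone, while the hindered ring A ketone forms no enamine.

Step 10
Reactants: 16 (E)-2-(Ar-methyl)-1-(2,2-dimethyl-4-oxo-3,4-dihydro-2H-pyran-6-yl)-3-(pyrrolidin-1-yl)prop-2-en-1-one
Product: 17 3-Ar-2-diazo-1-(2,2-dimethyl-4-oxo-3,4-dihydro-2H-pyran-6-yl)propan-1-one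
Conditions: TsN3, MeCN, rt → 40 °C
Reagents that add atoms: 4-methylbenzenesulfonyl azide, Cc1ccc(cc1)S(=O)(=O)N=[N+]=[N-]
Why: diazo transfer to an enaminone proceeds by (3+2) addition of the sulfonyl azide across the electron-rich C=C and cycloreversion of the triazoline to the α-diazo ketone and an N-sulfonyl formamidine (the enaminone counterpart of Regitz deformylative diazo transfer), under neutral conditions that spare the stereocentre and the pyranone.

Step 11
Reactants: 18 ethyl acetate
Product: 21 1-(triisopropylsilyloxy)propyne, via dibromo enolate 19 (not isolated), via lithium ynolate 20 (not isolated)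
Conditions: CH2Br2, LiTMP, THF, −78 °C; n-BuLi, −78 → 0 °C; TIPSCl, −78 °C → rt
Reagents that add atoms: dibromomethane, BrCBr; chlorotriisopropylsilane, CC(C)[Si](Cl)(C(C)C)C(C)C
Why: in the Kowalski ester homologation LiCHBr2 converts the ester into the dibromo ketone enolate, bromine–lithium exchange triggers a 1,2-methyl shift to the ynolate, and the bulky silyl chloride silylates on oxygen to give the silyl ynol ether.

Step 12
Reactants: 17 3-Ar-2-diazo-1-(2,2-dimethyl-4-oxo-3,4-dihydro-2H-pyran-6-yl)propan-1-one; 21 1-(triisopropylsilyloxy)propyne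
Product: 26 8-(Ar-methyl)-5-hydroxy-2,2,6-trimethyl-7-(triisopropylsilyloxy)chroman-4-one, via vinylketene 22 (not isolated), via cyclobutenone 23 (not isolated), via dienylketene 24 (not isolated), via cyclohexadienone 25 (not isolated)
Conditions: 21 (2 equiv), hν (400–420 nm LED), ClCH2CH2Cl (degassed), 20 °C; then 80 °C in the dark
Reagents that add atoms: none
Why: Excitation of the long-wavelength n→π* band of 17 should expel N2 with a concerted 1,2-shift of the pyranone carbon (C8–C8a bond) to give vinylketene 22, whose ketene C=C adds the siloxyalkyne by [2+2] cycloaddition (C5–C6 and C7–C8 bonds), the nucleophilic methyl-bearing alkyne carbon bonding to the ketene carbonyl carbon, to give cyclobutenone 23. On warming, 23 opens reversibly by four-electron electrocyclic ring opening to dienylketene 24, and the geometric isomer with the pyranone alkene cis to the ketene closes by six-electron electrocyclisation (C4a–C5 bond) to dienone 25, which enolises to the C5 phenol hydrogen-bonded to the C4 ketone. The closest known reaction is the second-generation Danheiser benzannulation (photochemical Wolff rearrangement of an unsaturated α-diazo ketone in the presence of a siloxyalkyne), here with a β-alkoxy enone as the migrating unsaturated group and an alkyl substituent on the diazo carbon. Ring B is the only ring closed, by thermal disrotatory six-electron electrocyclisation of the dienylketene onto C4a, and ring C is carried through intact. No lasting stereocentre is formed (the ring carbons of 23 and 25 are transient), and the neutral, base-free medium should leave the (R) centre of the side chain untouched. The step needs Wolff migration to beat 1,2-hydride shift from the bridging CH2 and needs the ring A ketone to stay unexcited; direct singlet excitation at 400–420 nm, where only the conjugated diazo chromophore should absorb, without metal carbenoid or triplet sensitiser, favours concerted shift of the sp2 carbon from the s-Z conformer, and because O1 is bonded to the migrating carbon the 8-substituted chromanone is the only constitutional outcome.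

Step 13
Reactants: 26 8-(Ar-methyl)-5-hydroxy-2,2,6-trimethyl-7-(triisopropylsilyloxy)chroman-4-one
Product: 27 8-(Ar-methyl)-5,7-dihydroxy-2,2,6-trimethylchroman-4-one
Conditions: TBAF, AcOH, THF, 0 °C → rt
Reagents that add atoms: none
Why: fluoride-mediated desilylation cleaves the aryl silyl ether through the strong Si–F bond, and the acetic acid buffer keeps phenoxide basicity low so that the chromanone does not open by retro-oxa-Michael reaction.

Step 14
Reactants: 27 8-(Ar-methyl)-5,7-dihydroxy-2,2,6-trimethylchroman-4-one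
Product: 28 8-({2,4-dihydroxy-6-methoxy-5-methyl-3-[(2R)-2-methylbutanoyl]phenyl}methyl)-5,7-dihydroxy-2,2,6-trimethyl-2,3-dihydro-4H-chromen-4-one (CNP0303209.1)
Conditions: H2 (1 atm), 10% Pd/C, EtOAc/EtOH, rt
Reagents that add atoms: none
Why: catalytic hydrogenolysis removes both benzyl aryl ethers under neutral conditions in which the chelated aryl ketones, the diarylmethane bridge and the α-stereocentre should be inert.

**Compound list**

1 | 2-methylphloroglucinol | Cc1c(O)cc(O)cc1O | starting material
2 | (R)-2-methylbutanoic acid | CC[C@@H](C)C(=O)O | starting material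
3 | (R)-2-methylbutanoyl chloride | CC[C@@H](C)C(=O)Cl | intermediate (not isolated)
4 | (R)-2-methyl-1-(2,4,6-trihydroxy-3-methylphenyl)butan-1-one | CC[C@@H](C)C(=O)c1c(O)c(C)c(O)cc1O | intermediate
5 | (R)-1-[2,6-dihydroxy-3-methyl-4-(prop-2-en-1-yloxy)phenyl]-2-methylbutan-1-one | CC[C@@H](C)C(=O)c1c(O)c(C)c(OCC=C)cc1O | intermediate
6 | (R)-2-methyl-1-[2,4,6-trihydroxy-3-methyl-5-(prop-2-en-1-yl)phenyl]butan-1-one | CC[C@@H](C)C(=O)c1c(O)c(C)c(O)c(CC=C)c1O | intermediate
7 | (R)-1-[2,6-dihydroxy-4-methoxy-3-methyl-5-(prop-2-en-1-yl)phenyl]-2-methylbutan-1-one | CC[C@@H](C)C(=O)c1c(O)c(C)c(OC)c(CC=C)c1O | intermediate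
8 | (R)-1-[2,6-bis(benzyloxy)-4-methoxy-3-methyl-5-(prop-2-en-1-yl)phenyl]-2-methylbutan-1-one | CC[C@@H](C)C(=O)c1c(OCc2ccccc2)c(C)c(OC)c(CC=C)c1OCc1ccccc1 | intermediate
9 | 9-(3-Ar-propyl)-9-borabicyclo[3.3.1]nonane | CC[C@@H](C)C(=O)c1c(OCc2ccccc2)c(C)c(OC)c(CCCB2C3CCCC2CCC3)c1OCc1ccccc1 | intermediate (not isolated)
10 | 3-Ar-propan-1-ol | CC[C@@H](C)C(=O)c1c(OCc2ccccc2)c(C)c(OC)c(CCCO)c1OCc1ccccc1 | intermediate
11 | 3-Ar-propanal | CC[C@@H](C)C(=O)c1c(OCc2ccccc2)c(C)c(OC)c(CCC=O)c1OCc1ccccc1 | intermediate
12 | butopyronoxyl (butyl 2,2-dimethyl-4-oxo-3,4-dihydro-2H-pyran-6-carboxylate) | CCCCOC(=O)C1=CC(=O)CC(C)(C)O1 | starting material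
13 | 2,2-dimethyl-4-oxo-3,4-dihydro-2H-pyran-6-carboxylic acid | OC(=O)C1=CC(=O)CC(C)(C)O1 | intermediate
14 | 2,2-dimethyl-4-oxo-3,4-dihydro-2H-pyran-6-carbonyl chloride | ClC(=O)C1=CC(=O)CC(C)(C)O1 | intermediate (not isolated)
15 | 1-[(E)-3-Ar-prop-1-en-1-yl]pyrrolidine | CC[C@@H](C)C(=O)c1c(OCc2ccccc2)c(C)c(OC)c(C/C=C/N2CCCC2)c1OCc1ccccc1 | intermediate (not isolated)
16 | (E)-2-(Ar-methyl)-1-(2,2-dimethyl-4-oxo-3,4-dihydro-2H-pyran-6-yl)-3-(pyrrolidin-1-yl)prop-2-en-1-one (alkene geometry of no consequence) | CC[C@@H](C)C(=O)c1c(OCc2ccccc2)c(C)c(OC)c(C/C(=C\N2CCCC2)C(=O)C2=CC(=O)CC(C)(C)O2)c1OCc1ccccc1 | intermediate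
17 | 3-Ar-2-diazo-1-(2,2-dimethyl-4-oxo-3,4-dihydro-2H-pyran-6-yl)propan-1-one | CC[C@@H](C)C(=O)c1c(OCc2ccccc2)c(C)c(OC)c(CC(=[N+]=[N-])C(=O)C2=CC(=O)CC(C)(C)O2)c1OCc1ccccc1 | intermediate
18 | ethyl acetate | CCOC(C)=O | starting material
19 | lithium 1,1-dibromoprop-1-en-2-olate | [Li+].CC([O-])=C(Br)Br | intermediate (not isolated)
20 | lithium prop-1-yn-1-olate | [Li+].CC#C[O-] | intermediate (not isolated)
21 | 1-(triisopropylsilyloxy)propyne | CC#CO[Si](C(C)C)(C(C)C)C(C)C | intermediate
22 | 2-(Ar-methyl)-2-(2,2-dimethyl-4-oxo-3,4-dihydro-2H-pyran-6-yl)ethen-1-one (vinylketene) | CC[C@@H](C)C(=O)c1c(OCc2ccccc2)c(C)c(OC)c(CC(=C=O)C2=CC(=O)CC(C)(C)O2)c1OCc1ccccc1 | intermediate (not isolated)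
23 | 4-(Ar-methyl)-4-(2,2-dimethyl-4-oxo-3,4-dihydro-2H-pyran-6-yl)-2-methyl-3-(triisopropylsilyloxy)cyclobut-2-en-1-one (either configuration at the ring sp3 carbon) | CC[C@@H](C)C(=O)c1c(OCc2ccccc2)c(C)c(OC)c(CC2(C3=CC(=O)CC(C)(C)O3)C(=O)C(C)=C2O[Si](C(C)C)(C(C)C)C(C)C)c1OCc1ccccc1 | intermediate (not isolated)
24 | 5-Ar-4-(2,2-dimethyl-4-oxo-3,4-dihydro-2H-pyran-6-yl)-2-methyl-3-(triisopropylsilyloxy)penta-1,3-dien-1-one (pyranonyl group cis to the ketene-bearing carbon) | CC[C@@H](C)C(=O)c1c(OCc2ccccc2)c(C)c(OC)c(C/C(C2=CC(=O)CC(C)(C)O2)=C(\O[Si](C(C)C)(C(C)C)C(C)C)C(C)=C=O)c1OCc1ccccc1 | intermediate (not isolated)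
25 | 8-(Ar-methyl)-2,2,6-trimethyl-7-(triisopropylsilyloxy)-2,3-dihydro-4H-chromene-4,5(4aH)-dione (either configuration at C4a) | CC[C@@H](C)C(=O)c1c(OCc2ccccc2)c(C)c(OC)c(CC2=C3OC(C)(C)CC(=O)C3C(=O)C(C)=C2O[Si](C(C)C)(C(C)C)C(C)C)c1OCc1ccccc1 | intermediate (not isolated)
26 | 8-(Ar-methyl)-5-hydroxy-2,2,6-trimethyl-7-(triisopropylsilyloxy)chroman-4-one | CC[C@@H](C)C(=O)c1c(OCc2ccccc2)c(C)c(OC)c(Cc2c(O[Si](C(C)C)(C(C)C)C(C)C)c(C)c(O)c3c2OC(C)(C)CC3=O)c1OCc1ccccc1 | intermediate
27 | 8-(Ar-methyl)-5,7-dihydroxy-2,2,6-trimethylchroman-4-one | CC[C@@H](C)C(=O)c1c(OCc2ccccc2)c(C)c(OC)c(Cc2c(O)c(C)c(O)c3c2OC(C)(C)CC3=O)c1OCc1ccccc1 | intermediate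
28 | 8-({2,4-dihydroxy-6-methoxy-5-methyl-3-[(2R)-2-methylbutanoyl]phenyl}methyl)-5,7-dihydroxy-2,2,6-trimethyl-2,3-dihydro-4H-chromen-4-one | CC[C@@H](C)C(=O)c1c(O)c(C)c(OC)c(Cc2c(O)c(C)c(O)c3c2OC(C)(C)CC3=O)c1O | target

**Step count and risks**

Total steps: 14. Longest linear sequence: 12 (steps 1–7, 9, 10, 12, 13, 14).

Steps most likely to fail:

Step 12. The excited diazo ketone may undergo 1,2-hydride shift from the bridging CH2, or carbene insertion into a benzyloxy C–H bond, faster than migration of the pyranone carbon, and the vinylketene may dimerise before the alkyne adds. The fallback gives up the benzannulation and builds the methylene bridge by classical Mannich and ortho-quinone methide coupling of two separately made halves. It sets out from 4 and 1 and comes back at 28. Compound 4 is methylated at the hydroxyl para to the acyl group (MeI, K2CO3, acetone) to (R)-1-(2,6-dihydroxy-4-methoxy-3-methylphenyl)-2-methylbutan-1-one F1. Compound 1 is condensed with 3-methylbut-2-enoic acid (MeSO3H, P2O5, 70 °C), and 5,7-dihydroxy-2,2,6-trimethylchroman-4-one F2 is separated from its 8-methyl regioisomer. Aminomethylation of F2 at its only free ring carbon with Me2N=CH2+ I− gives 8-[(dimethylamino)methyl]-5,7-dihydroxy-2,2,6-trimethylchroman-4-one F3. Heating F3 with F1 in dioxane releases the ortho-quinone methide, which is captured at C5′ of F1 to give 28 directly. The price is that the position of O1 relative to the bridge then rests on a separation of chromanone isomers.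

Step 10. Cycloaddition of the sulfonyl azide at the trisubstituted, sterically shielded enaminone carbon may be slow or the triazoline may fragment in another direction. The fallback delivers the diazo group to an enolate. It sets out from 16 and comes back at 17. Hydrolysis of 16 (1 M HCl, THF, rt) gives the hydroxymethylene ketone (Z)-2-(Ar-methyl)-1-(2,2-dimethyl-4-oxo-3,4-dihydro-2H-pyran-6-yl)-3-hydroxyprop-2-en-1-one F4. Regitz deformylative diazo transfer (TsN3, Et3N, MeCN, 0 °C) on the much more nucleophilic enolate of F4 then gives 17 with loss of the formyl group as N-formyl sulfonamide.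

Step 9. The aldehyde enamine may self-condense, or add in Michael fashion to the pyranone, instead of being C-acylated. The fallback brings in the diazo carbon as a nucleophilic diazoalkane. It sets out from 8, uses acid chloride 14, and comes back at 17. Lemieux–Johnson cleavage of 8 (cat. OsO4, NaIO4, 2,6-lutidine, dioxane/H2O) gives 2-Ar-acetaldehyde F5. Excess N2H4·H2O in EtOH at 0 °C gives (E)-(2-Ar-ethylidene)hydrazine F6. Dehydrogenation of F6 with activated DMSO (DMSO, (COCl)2, Et3N, THF, −78 °C) gives 2-Ar-1-diazoethane F7, which is acylated in the same flask by 14 in the presence of Et3N to give 17.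

**Further compounds**

F1 | step 12 | (R)-1-(2,6-dihydroxy-4-methoxy-3-methylphenyl)-2-methylbutan-1-one | CC[C@@H](C)C(=O)c1c(O)c(C)c(OC)cc1O
F2 | step 12 | 5,7-dihydroxy-2,2,6-trimethylchroman-4-one | Cc1c(O)cc2OC(C)(C)CC(=O)c2c1O
F3 | step 12 | 8-[(dimethylamino)methyl]-5,7-dihydroxy-2,2,6-trimethylchroman-4-one | CN(C)Cc1c(O)c(C)c(O)c2C(=O)CC(C)(C)Oc12
F4 | step 10 | (Z)-2-(Ar-methyl)-1-(2,2-dimethyl-4-oxo-3,4-dihydro-2H-pyran-6-yl)-3-hydroxyprop-2-en-1-one | CC[C@@H](C)C(=O)c1c(OCc2ccccc2)c(C)c(OC)c(C/C(=C/O)C(=O)C2=CC(=O)CC(C)(C)O2)c1OCc1ccccc1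
F5 | step 9 | 2-Ar-acetaldehyde | CC[C@@H](C)C(=O)c1c(OCc2ccccc2)c(C)c(OC)c(CC=O)c1OCc1ccccc1
F6 | step 9 | (E)-(2-Ar-ethylidene)hydrazine | CC[C@@H](C)C(=O)c1c(OCc2ccccc2)c(C)c(OC)c(C/C=N/N)c1OCc1ccccc1
F7 | step 9 | 2-Ar-1-diazoethane | CC[C@@H](C)C(=O)c1c(OCc2ccccc2)c(C)c(OC)c(CC=[N+]=[N-])c1OCc1ccccc1
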